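**Retrosynthetic overview**
1. Tetronic acid (last ring, only stereocentre): open the lactone to the acyclic 4-hydroxy-3-oxo ester; its carbinol comes from enantioselective hydroxylation of the β-keto ester dianion (oxidation of the terminal unit, then lactonisation, as in the presumed biogenesis).
2. β-Keto ester: γ-alkylation of the ethyl 2-methylacetoacetate dianion with the allylic bromide of the difuran chain.
3. Central 2,4-disubstituted furan: cyclodehydration of a 4-hydroxy-enone (ketone plus allylic CH2OH of one oxidised isoprene unit), made by Wittig union of an α-hydroxy ketone with a 3-furyl keto-ylide.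
4. α-Hydroxy ketone from (E)-geranylacetone by oxidation of the terminal (E)-methyl (SeO2) and of the acetyl methyl (enolate hydroxylation); ylide from 3-bromofuran and epichlorohydrin.
5. Ring order: terminal furan bought → central furan (step 6) → tetronic acid (step 9).

Assumption: (+)-(camphorsulfonyl)oxaziridine gives the (S)-carbinol in step 9, by analogy with its behaviour towards Z-enolates of acyclic ketones; if a model run shows the opposite sense, the (−)-reagent is used.

**Step 1**
Reactants: 1 (E)-geranylacetone [(5E)-6,10-dimethylundeca-5,9-dien-2-one]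
Product: 2 (5E,9E)-11-hydroxy-6,10-dimethylundeca-5,9-dien-2-one
Conditions: SeO2 (0.5 equiv), t-BuOOH (3 equiv), salicylic acid (cat.), CH2Cl2, rt
Reagents that add atoms: tert-butyl hydroperoxide, CC(C)(C)OO (net oxygen source, transferred through selenium dioxide, O=[Se]=O)
Why: Sharpless-type SeO2/t-BuOOH allylic oxidation (ene reaction, then [2,3]-sigmatropic shift) attacks the terminal trisubstituted alkene at its (E)-methyl group and so gives the (E)-allylic alcohol, while the ketone α-positions do not react at room temperature.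

**Step 2**
Reactants: 2 (5E,9E)-11-hydroxy-6,10-dimethylundeca-5,9-dien-2-one
Product: 4 (5E,9E)-1,11-dihydroxy-6,10-dimethylundeca-5,9-dien-2-one, via dipotassium alkoxide-enolate 3 (not isolated)
Conditions: KHMDS (2.2 equiv), THF, −78 °C (inverse addition); (±)-2-(phenylsulfonyl)-3-phenyloxaziridine (1.3 equiv), −78 °C; AcOH quench
Reagents that add atoms: 2-(phenylsulfonyl)-3-phenyloxaziridine, O=S(=O)(c1ccccc1)N1OC1c1ccccc1
Why: Davis enolate oxidation: KHMDS forms the alkoxide and then the kinetic enolate on the methyl side, which is hydroxylated by the N-sulfonyloxaziridine without touching the alkenes; no stereocentre is formed.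

**Step 3**
Reactants: 5 3-bromofuran; 6 (±)-epichlorohydrin
Product: 8 (±)-1-chloro-3-(furan-3-yl)propan-2-ol, via 3-furyllithium 7 (not isolated)
Conditions: n-BuLi (1.0 equiv), THF, −78 °C; BF3·OEt2 (1.1 equiv), then 6, −78 °C; AcOH quench
Reagents that add atoms: none
Why: Bromine–lithium exchange gives 3-furyllithium, which opens the BF3-activated epoxide at its unsubstituted carbon (SN2) faster than it displaces chloride; the carbinol centre is racemic and is removed in step 4.

**Step 4**
Reactants: 8 (±)-1-chloro-3-(furan-3-yl)propan-2-ol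
Product: 9 1-chloro-3-(furan-3-yl)propan-2-one
Conditions: Dess–Martin periodinane (1.2 equiv), CH2Cl2, 0 °C → rt
Reagents that add atoms: none
Why: Dess–Martin oxidation of the secondary alcohol is mild enough for the furan and the α-chloro ketone.

**Step 5**
Reactants: 9 1-chloro-3-(furan-3-yl)propan-2-one
Product: 11 1-(furan-3-yl)-3-(triphenyl-λ5-phosphanylidene)propan-2-one, via phosphonium chloride 10 (not isolated)
Conditions: PPh3 (1.05 equiv), PhMe, 80 °C; then aq. Na2CO3, CH2Cl2, rt
Reagents that add atoms: triphenylphosphine, c1ccc(cc1)P(c1ccccc1)c1ccccc1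
Why: SN2 alkylation of triphenylphosphine by the α-chloro ketone gives the phosphonium salt, whose P–CH2 proton is removed by carbonate to give the keto-stabilised ylide.

**Step 6**
Reactants: 4 (5E,9E)-1,11-dihydroxy-6,10-dimethylundeca-5,9-dien-2-one; 11 1-(furan-3-yl)-3-(triphenyl-λ5-phosphanylidene)propan-2-one
Product: 13 (2E,6E)-9-[5-(furan-3-ylmethyl)furan-3-yl]-2,6-dimethylnona-2,6-dien-1-ol, via (3Z)-4-hydroxy-enone 12 (not isolated)
Conditions: PhMe, 100 °C, 24 h; then PPTS (10 mol%), 80 °C
Reagents that add atoms: none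
Why: Wittig olefination of the hydroxyl-activated ketone gives the 4-hydroxy-enone, whose hydroxyl adds to the ketone and whose hemiketal loses water under PPTS (Paal–Knorr-type cyclodehydration driven by aromatisation); no stereocentre is formed and the acid also funnels any E-enone to the furan.

**Step 7**
Reactants: 13 (2E,6E)-9-[5-(furan-3-ylmethyl)furan-3-yl]-2,6-dimethylnona-2,6-dien-1-ol
Product: 14 4-[(3E,7E)-9-bromo-4,8-dimethylnona-3,7-dien-1-yl]-2-(furan-3-ylmethyl)furan
Conditions: CBr4 (1.2 equiv), PPh3 (1.25 equiv), CH2Cl2, −20 → 0 °C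
Reagents that add atoms: carbon tetrabromide, BrC(Br)(Br)Br
Why: The Appel reaction converts the primary allylic alcohol to the bromide by SN2 under neutral conditions, so the alkene geometry and the acid-sensitive furans are kept.

**Step 8**
Reactants: 14 4-[(3E,7E)-9-bromo-4,8-dimethylnona-3,7-dien-1-yl]-2-(furan-3-ylmethyl)furan; 15 ethyl 2-methyl-3-oxobutanoate
Product: 17 ethyl (6E,10E)-13-[5-(furan-3-ylmethyl)furan-3-yl]-2,6,10-trimethyl-3-oxotrideca-6,10-dienoate, via sodium lithium dianion 16 (not isolated)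
Conditions: 15 (1.5 equiv), NaH, THF, 0 °C; n-BuLi, 0 °C; then 14, 0 °C; cold 1 M HCl work-up
Reagents that add atoms: none
Why: Weiler dianion alkylation: the γ-carbanion of the β-keto ester dianion is the most nucleophilic site and displaces the primary allylic bromide by SN2, so the E-alkene is kept; the C-2 centre is epimerisable and disappears in step 9.

**Step 9**
Reactants: 17 ethyl (6E,10E)-13-[5-(furan-3-ylmethyl)furan-3-yl]-2,6,10-trimethyl-3-oxotrideca-6,10-dienoate
Product: 20 (5S)-5-[(2E,6E)-9-[5-(furan-3-ylmethyl)furan-3-yl]-2,6-dimethylnona-2,6-dien-1-yl]-4-hydroxy-3-methylfuran-2(5H)-one, via keto ester dianion 18 (not isolated), via (4S)-4-hydroxy-3-oxo ester 19 (not isolated)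
Conditions: NaH (1.05 equiv), THF, 0 °C; LDA (1.05 equiv), −78 °C; (+)-(camphorsulfonyl)oxaziridine (1.2 equiv), −78 → 0 °C; then 1 M HCl, rt
Reagents that add atoms: (+)-(2R,8aS)-10-(camphorylsulfonyl)oxaziridine, CC1(C)[C@@H]2CC[C@]13CS(=O)(=O)N4O[C@@]34C2
Why: Proposed new method: the dianion reacts at its far more nucleophilic γ-carbon (as in Weiler alkylations) with the electrophilic oxygen of the chiral N-sulfonyloxaziridine, whose camphor skeleton shields one face of the Z-configured γ-enolate so that the (S)-alkoxide forms, and this alkoxide then attacks the ester (5-exo-trig, loss of ethoxide) to close the tetronic acid as the stabilised tetronate; the closest known reaction types are the Davis asymmetric hydroxylation of ketone enolates and the spontaneous lactonisation of γ-hydroxy β-keto esters to tetronic acids.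

**Compound list**
1 | (E)-geranylacetone, (5E)-6,10-dimethylundeca-5,9-dien-2-one | CC(=O)CC/C=C(C)/CCC=C(C)C | starting material
2 | (5E,9E)-11-hydroxy-6,10-dimethylundeca-5,9-dien-2-one | CC(=O)CC/C=C(C)/CC/C=C(C)/CO | intermediate
3 | dipotassium alkoxide-enolate of 2 (formed in flask) | [K+].[K+].C=C([O-])CC/C=C(C)/CC/C=C(C)/C[O-] | intermediate
4 | (5E,9E)-1,11-dihydroxy-6,10-dimethylundeca-5,9-dien-2-one | OCC(=O)CC/C=C(C)/CC/C=C(C)/CO | intermediate
5 | 3-bromofuran | Brc1ccoc1 | starting material
6 | (±)-epichlorohydrin | ClCC1CO1 | starting material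
7 | 3-furyllithium (formed in flask) | [Li]c1ccoc1 | intermediate
8 | (±)-1-chloro-3-(furan-3-yl)propan-2-ol | OC(CCl)Cc1ccoc1 | intermediate
9 | 1-chloro-3-(furan-3-yl)propan-2-one | O=C(CCl)Cc1ccoc1 | intermediate
10 | [3-(furan-3-yl)-2-oxopropyl]triphenylphosphonium chloride (formed in flask) | [Cl-].O=C(Cc1ccoc1)C[P+](c1ccccc1)(c1ccccc1)c1ccccc1 | intermediate
11 | 1-(furan-3-yl)-3-(triphenyl-λ5-phosphanylidene)propan-2-one | O=C(Cc1ccoc1)C=P(c1ccccc1)(c1ccccc1)c1ccccc1 | intermediate
12 | (3Z,7E,11E)-1-(furan-3-yl)-13-hydroxy-4-(hydroxymethyl)-8,12-dimethyltrideca-3,7,11-trien-2-one (formed in flask) | O=C(Cc1ccoc1)/C=C(\CO)CC/C=C(C)/CC/C=C(C)/CO | intermediate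
13 | (2E,6E)-9-[5-(furan-3-ylmethyl)furan-3-yl]-2,6-dimethylnona-2,6-dien-1-ol | OC/C(C)=C/CC/C(C)=C/CCc1coc(Cc2ccoc2)c1 | intermediate
14 | 4-[(3E,7E)-9-bromo-4,8-dimethylnona-3,7-dien-1-yl]-2-(furan-3-ylmethyl)furan | BrC/C(C)=C/CC/C(C)=C/CCc1coc(Cc2ccoc2)c1 | intermediate
15 | ethyl 2-methyl-3-oxobutanoate (ethyl 2-methylacetoacetate) | CCOC(=O)C(C)C(C)=O | starting material
16 | sodium lithium dianion of 15 (formed in flask) | [Na+].[Li+].CCOC(=O)C(C)=C([O-])[CH2-] | intermediate
17 | ethyl (6E,10E)-13-[5-(furan-3-ylmethyl)furan-3-yl]-2,6,10-trimethyl-3-oxotrideca-6,10-dienoate (C-2 epimers) | CCOC(=O)C(C)C(=O)CC/C(C)=C/CC/C(C)=C/CCc1coc(Cc2ccoc2)c1 | intermediate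
18 | sodium lithium dianion of 17 (formed in flask) | [Na+].[Li+].CCOC(=O)C(C)=C([O-])[CH-]C/C(C)=C/CC/C(C)=C/CCc1coc(Cc2ccoc2)c1 | intermediate
19 | ethyl (4S,6E,10E)-13-[5-(furan-3-ylmethyl)furan-3-yl]-4-hydroxy-2,6,10-trimethyl-3-oxotrideca-6,10-dienoate (formed in flask) | CCOC(=O)C(C)C(=O)[C@@H](O)C/C(C)=C/CC/C(C)=C/CCc1coc(Cc2ccoc2)c1 | intermediate
20 | (5S)-5-[(2E,6E)-9-[5-(furan-3-ylmethyl)furan-3-yl]-2,6-dimethylnona-2,6-dien-1-yl]-4-hydroxy-3-methylfuran-2(5H)-one | CC1=C(O)[C@H](C/C(C)=C/CC/C(C)=C/CCc2coc(Cc3ccoc3)c2)OC1=O | target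

**Totals**
Total step count: 9. Longest linear sequence: 7 steps (3-bromofuran 5 to 20, steps 3–9); the geranylacetone branch is 6 steps (1, 2, 6–9).

**Steps most likely to fail, each with a fallback**

Step 9 (hydroxylation and lactonisation). The γ-hydroxylation of a β-keto ester dianion with a chiral oxaziridine is unprecedented, so both the level of enantioselectivity and the sense of induction are uncertain. The fallback sets the stereocentre by auxiliary-controlled alkylation instead of oxidation; it sets out from bromide 14 and comes back at 19, which lactonises to 20. Commercial (R)-4-benzyloxazolidin-2-one is N-acylated with (tert-butyldimethylsilyloxy)acetyl chloride to give the silyl glycolyl imide F1. Its sodium enolate (NaHMDS, THF, −78 °C) is alkylated with 14 (Bu4NI cat.) on the face away from the benzyl group to give the (2S)-2-silyloxy imide F2. The lithium enolate of ethyl propionate then displaces the auxiliary (Claisen-type acylation) to give the 4-silyloxy β-keto ester F3. TBAF buffered with AcOH removes the silyl group to give 19, which closes to 20 as in step 9.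

Step 6 (Wittig olefination and cyclodehydration). Keto-stabilised ylides are sluggish towards ketones, and the α-hydroxy ketone may degrade on long heating. The fallback replaces the enone by an alkyne as the masked ketone; it sets out from 4 and comes back at 13. 3-Furanmethanol and PBr3 give 3-(bromomethyl)furan F4. CuCl-catalysed coupling with ethynylmagnesium bromide gives 3-(prop-2-yn-1-yl)furan F5. F5 is deprotonated with EtMgBr (3.2 equiv, the excess serving the two hydroxyls) and added to ketone 4 to give the alkynyl triol F6. AgNO3 on silica (10 mol%) then brings about 5-endo-dig attack of the primary hydroxyl on the alkyne and loss of water to give 13.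

Step 2 (enolate hydroxylation). The methyl-ketone enolate may give regioisomers, self-aldol products or addition to the sulfonimine by-product. The fallback introduces the oxygen through a diazo ketone; it sets out from 2 and comes back at 4. LiHMDS (2.2 equiv) and 2,2,2-trifluoroethyl trifluoroacetate give the trifluoroacetyl diketone F7. Methanesulfonyl azide, Et3N and water in MeCN give the diazo ketone F8 by detrifluoroacetylative diazo transfer. Dilute H2SO4 in THF–water then gives 4 by protonation, loss of nitrogen and capture of water.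

**Further compounds**
F1 | step 9 | (4R)-4-benzyl-3-{[tert-butyl(dimethyl)silyl]oxyacetyl}-1,3-oxazolidin-2-one | O=C1OC[C@@H](Cc2ccccc2)N1C(=O)CO[Si](C)(C)C(C)(C)C
F2 | step 9 | (4R)-4-benzyl-3-[(2S,4E,8E)-2-{[tert-butyl(dimethyl)silyl]oxy}-11-[5-(furan-3-ylmethyl)furan-3-yl]-4,8-dimethylundeca-4,8-dienoyl]-1,3-oxazolidin-2-one | O=C1OC[C@@H](Cc2ccccc2)N1C(=O)[C@@H](O[Si](C)(C)C(C)(C)C)C/C(C)=C/CC/C(C)=C/CCc1coc(Cc2ccoc2)c1
F3 | step 9 | ethyl (4S,6E,10E)-4-{[tert-butyl(dimethyl)silyl]oxy}-13-[5-(furan-3-ylmethyl)furan-3-yl]-2,6,10-trimethyl-3-oxotrideca-6,10-dienoate | CCOC(=O)C(C)C(=O)[C@@H](O[Si](C)(C)C(C)(C)C)C/C(C)=C/CC/C(C)=C/CCc1coc(Cc2ccoc2)c1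
F4 | step 6 | 3-(bromomethyl)furan | BrCc1ccoc1
F5 | step 6 | 3-(prop-2-yn-1-yl)furan | C#CCc1ccoc1
F6 | step 6 | (7E,11E)-1-(furan-3-yl)-4-(hydroxymethyl)-8,12-dimethyltrideca-7,11-dien-2-yne-4,13-diol (racemic) | OCC(O)(C#CCc1ccoc1)CC/C=C(C)/CC/C=C(C)/CO
F7 | step 2 | (7E,11E)-1,1,1-trifluoro-13-hydroxy-8,12-dimethyltrideca-7,11-diene-2,4-dione | O=C(CC(=O)C(F)(F)F)CC/C=C(C)/CC/C=C(C)/CO
F8 | step 2 | (5E,9E)-1-diazo-11-hydroxy-6,10-dimethylundeca-5,9-dien-2-one | [N-]=[N+]=CC(=O)CC/C=C(C)/CC/C=C(C)/CO
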